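Start at the late end of the run, where your hunch that more scavenger buys conversion has to show, with the flasks as they stand:

- south-east: electrophile 0.50 M; nucleophile 0.600 M; scavenger 0.500 M; time 80 s
- south: electrophile 0.50 M; nucleophile 0.600 M; scavenger 1.00 M; time 80 s

    electrophile + nucleophile → acid set free + target (k1 = 0.130 M⁻¹ s⁻¹)
    nucleophile + acid set free ⇌ protonated nucleophile, settled at all times (K2 = 67 M⁻¹)
    electrophile → decomposition product (k3 = 3.97 × 10⁻⁴ s⁻¹)
    acid set free → by-product carried off (k4 = 1.67 s⁻¹)
    nucleophile + acid set free ⇌ idle adduct, settled at all times (K5 = 280 M⁻¹)
    acid set free + scavenger → scavenged by-product (k6 = 6.01 M⁻¹ s⁻¹)

1. part of the electrophile that has reacted at the end, south-east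
2. part of the electrophile that has reacted at the end, south
3. what raising the concentration of scavenger from its lowest to its highest value here does to the part of the electrophile that has reacted (changes below 5 percentage points count as none) (no change / it rises / it falls)

Each target formed costs one electrophile and one nucleophile, so carry the nucleophile surplus, the charged nucleophile less the charged electrophile, 0.100 M. Turn the constants into half-lives at the charged amounts. South-east, the electrophile needs 8.89 s by the target step, while free acid needs 0.231 s by the scavenger and 0.415 s by carrying off, far shorter. Decomposition takes 29.1 min, long against the run. So suppose acid leaves at once; the nucleophile then stays one surplus above the electrophile, and the second-order law gives a clean figure: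

exponent = rate constant of the target step × surplus × time = 1.04

electrophile left = surplus ÷ ((charged nucleophile ÷ charged electrophile) × e^exponent − 1) = 0.0418 M

part reacted = 91.6%

Scavenger appears nowhere in that figure. I take it to act through the acid held on nucleophile, with a combined balance constant of 347 M⁻¹, and I take the nucleophile so tied up, and with it the gap below the clean figure, to go inversely with the clearing rate, meaning carrying off plus scavenger at its charge. South has 1.64 times the clearing rate of south-east, so on that assumption a move of 5 percentage points needs a south-east gap of 13 points. I expect a narrower gap, so I say no change.

The forecast gave 87% and 88.5%, with south-east lower than my clean figure, and no change, in the words “Doubling the scavenger changes conversion by only 1–2 points, so this counts as no change.”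

The flasks give 87.2% in south-east and 89.0% in south, a change of 1.8 points, so no change; the south-east gap is 4.4 points. In south-east the target step had half its turnover up to the end of the run behind it by 12.3 s, while carrying off reached that mark at 31.6 s, and the idle adduct fell from 0.0667 M at 40.0 s to 0.0231 M at 80.0 s. At 800 s south-east holds 17.8% of its nucleophile, against 16.7% from the surplus.

With 1.2 M of electrophile the surplus turns negative, −0.600 M, making nucleophile the limiting reagent and capping target at 50.0% of the electrophile charged. That flask gives 49.5% target, with 0.98% of its nucleophile left.

(The constants used here belong to no real substance; the run is a simulation.)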